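## Retrosynthetic overview

1. The target (germacrane numbering, C1–C15) is reached from a fully silylated 11,13-dihydro epoxy macrolactone by late C13 methylenation, C8 angeloylation and desilylation.
2. Key disconnection: the C1–C10 bond of the oxirane. The enabling feature is the trisubstituted C1–O–C10 oxirane inside the ten-membered carbocycle (C10 quaternary, carrying the C14 methyl), which is the retron of a methyl ketone plus a sulfonium ylide. The Z-C4=C5 alkene and the trans-fused C6/C7 γ-lactone bend the seco-chain so that C1 can reach C10. One step closes the ten-membered ring and the oxirane and sets C1 and C10.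
3. The seco keto sulfonium salt comes from a C1–C3 aldehyde and an alkenyl iodide (Nozaki–Hiyama–Kishi at C3–C4, then CBS reduction for C3). The C10 ketone comes from Tsuji–Wacker oxidation of an allyl group added at C8 by Brown allylation.
4. The lactone is made first: an Evans syn-aldol of a succinyl imide with a Z-β-iodoenal sets C6/C7 and lactonises. The iodoenal comes from but-2-yne-1,4-diol by trans-hydroalumination/iodination, which fixes the C4=C5 geometry.
5. Ring order: γ-lactone (step 5), then ten-membered carbocycle and oxirane together (step 17).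

Key step: step 17

Assumption: the SMILES is read as the (1R,3S,4Z,6R,7R,8R,10R) heliangolide (trans-fused 6,12-olide, trans 1,10-oxirane, 8-angelate). "Target configuration" at a centre means the spatial arrangement found in the target; the CIP letter of an intermediate may differ.

## Route

Step 1
Reactants: 1 but-2-yne-1,4-diol
Product: 2 4-(tert-butyldiphenylsilyloxy)but-2-yn-1-ol
Conditions: TBDPSCl (1 equiv), imidazole, diol 1 (4 equiv), DMF, 0 °C → rt
Reagents that add atoms: tert-butyl(chloro)diphenylsilane, CC(C)(C)[Si](Cl)(c1ccccc1)c1ccccc1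
Why: Silyl ether formation; with the symmetrical diol in excess the monosilyl ether should dominate, and no stereocentre is involved.

Step 2
Reactants: 2 4-(tert-butyldiphenylsilyloxy)but-2-yn-1-ol
Product: 3 (Z)-4-(tert-butyldiphenylsilyloxy)-3-iodobut-2-en-1-ol
Conditions: NaAlH2(OCH2CH2OMe)2 (Red-Al), THF, 0 °C; then I2, −78 → 0 °C
Reagents that add atoms: iodine, [I][I]
Why: Hydroxyl-directed trans-hydroalumination of the propargylic alcohol delivers hydride to the proximal alkyne carbon and aluminium to the distal one, and iodinolysis with retention should give the Z-iodoalkene (iodine cis to CH2OH), which fixes the later C4=C5 geometry.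

Step 3
Reactants: 3 (Z)-4-(tert-butyldiphenylsilyloxy)-3-iodobut-2-en-1-ol
Product: 4 (Z)-4-(tert-butyldiphenylsilyloxy)-3-iodobut-2-enal
Conditions: MnO2 (activated, excess), CH2Cl2, rt, dark
Reagents that add atoms: none
Why: Allylic alcohol oxidation with MnO2 is neutral and should leave the Z-iodoalkene and the silyl ether intact.

Step 4
Reactants: 5 (S)-4-benzyl-1,3-oxazolidin-2-one; 6 methyl 4-chloro-4-oxobutanoate
Product: 7 methyl 4-[(S)-4-benzyl-2-oxo-1,3-oxazolidin-3-yl]-4-oxobutanoate
Conditions: n-BuLi, THF, −78 °C; then 6, −78 → 0 °C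
Reagents that add atoms: none
Why: N-Acylation of the lithiated oxazolidinone by the acid chloride is much faster than attack on the methyl ester at −78 °C.

Step 5
Reactants: 7 methyl 4-[(S)-4-benzyl-2-oxo-1,3-oxazolidin-3-yl]-4-oxobutanoate; 4 (Z)-4-(tert-butyldiphenylsilyloxy)-3-iodobut-2-enal
Product: 9 lactone imide (trans-γ-butyrolactone C6–O–C12; C6 carries the (Z)-2-iodo-3-(TBDPS-oxy)prop-1-enyl group; C7 carries the acyl oxazolidinone), via syn-aldol adduct 8 (not isolated)
Conditions: Bu2BOTf, i-Pr2NEt, CH2Cl2, −78 → 0 °C; then 4, −78 → 0 °C; pH 7 buffer, MeOH, H2O2, 0 °C; then PPTS (cat.), CH2Cl2, rt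
Reagents that add atoms: none
Why: Evans syn-aldol reaction: the Z-boron enolate of the imide (the ester is not enolised) adds through a chair transition state on the face away from the benzyl group, which sets C6 and C7 syn in the target configuration, and the γ-hydroxy ester then closes to the trans-disubstituted butyrolactone with loss of methanol.

Step 6
Reactants: 9 lactone imide
Product: 10 lactone aldehyde (as 9, with C7 carrying the C8 formyl group)
Conditions: Cp2Zr(H)Cl (1.5 equiv), THF, rt; aqueous work-up
Reagents that add atoms: none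
Why: Reduction of the N-acyl oxazolidinone by Cp2Zr(H)Cl stops at a zirconated hemiaminal that releases the aldehyde on work-up, a known amide-to-aldehyde reduction that should spare the lactone, the alkenyl iodide and the C7 centre.

Step 7
Reactants: 10 lactone aldehyde
Product: 11 homoallylic alcohol (as 10, with C7 carrying CH(OH)CH2CH=CH2; C8 in the target configuration)
Conditions: (+)-Ipc2BOMe, allylMgBr, Et2O, 0 °C → rt; then 10, −78 °C; pH 7 buffer, H2O2, MeOH, 0 °C
Reagents that add atoms: allylmagnesium bromide, C=CC[Mg]Br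
Why: Brown allylation: the allylborane adds through a chair transition state in which the isopinocampheyl groups select the aldehyde face, so C8 is set by the reagent (target configuration, anti-Felkin with respect to C7), and the neutral low-temperature conditions avoid β-elimination of the lactone oxygen.

Step 8
Reactants: 11 homoallylic alcohol
Product: 12 C8 triethylsilyl ether of 11
Conditions: TESOTf, 2,6-lutidine, CH2Cl2, −78 °C
Reagents that add atoms: triethylsilyl trifluoromethanesulfonate, CC[Si](CC)(CC)OS(=O)(=O)C(F)(F)F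
Why: Silylation with the silyl triflate under weakly basic conditions caps the C8 hydroxyl before it can translactonise onto C12.

Step 9
Reactants: 13 3-(4-methoxybenzyloxy)propan-1-ol
Product: 14 3-(4-methoxybenzyloxy)propanal
Conditions: Dess–Martin periodinane, CH2Cl2, rt
Reagents that add atoms: none
Why: Dess–Martin oxidation of a primary alcohol to the aldehyde without over-oxidation.

Step 10
Reactants: 12 C8 triethylsilyl ether (alkenyl iodide); 14 3-(4-methoxybenzyloxy)propanal
Product: 15 C3 allylic alcohol (C1–C15 seco chain; C1 OPMB; C15 OTBDPS; C8 OTES; terminal alkene at C10; both C3 epimers)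
Conditions: CrCl2 (4 equiv), NiCl2 (1 mol %), DMF, rt
Reagents that add atoms: none
Why: Nozaki–Hiyama–Kishi coupling: the alkenylchromium formed with NiCl2 catalysis keeps the alkene geometry (C3 ends cis to C6) and adds only to the aldehyde, leaving lactone and silyl ethers; C3 is formed without control and is corrected in steps 11 and 12.

Step 11
Reactants: 15 C3 allylic alcohol (epimer mixture)
Product: 16 C3 enone
Conditions: Dess–Martin periodinane, CH2Cl2, 0 °C → rt
Reagents that add atoms: none
Why: Dess–Martin oxidation converges both C3 epimers into one enone under neutral conditions that should not isomerise the Z-alkene.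

Step 12
Reactants: 16 C3 enone
Product: 17 (3S)-allylic alcohol
Conditions: (R)-2-methyl-CBS-oxazaborolidine (0.3 equiv), catecholborane, toluene, −78 °C
Reagents that add atoms: none
Why: Corey–Bakshi–Shibata reduction: the α-branched alkenyl group acts as the large substituent, so the (R)-oxazaborolidine directs hydride to the face that gives the 3S alcohol, and catecholborane at −78 °C should not touch the lactone or the terminal alkene.

Step 13
Reactants: 17 (3S)-allylic alcohol
Product: 18 C3 tert-butyldimethylsilyl ether of 17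
Conditions: TBSOTf, 2,6-lutidine, CH2Cl2, −78 °C
Reagents that add atoms: tert-butyldimethylsilyl trifluoromethanesulfonate, CC(C)(C)[Si](C)(C)OS(=O)(=O)C(F)(F)F
Why: Standard silylation of the secondary allylic alcohol with the silyl triflate.

Step 14
Reactants: 18 C3 tert-butyldimethylsilyl ether (terminal alkene)
Product: 19 C10 methyl ketone
Conditions: PdCl2 (10 mol %), CuCl, O2 (1 atm), DMF/H2O (7:1), rt
Reagents that add atoms: water, O
Why: Tsuji–Wacker oxidation: Markovnikov hydroxypalladation of the monosubstituted alkene gives the methyl ketone, while the hindered, electron-poor trisubstituted C4=C5 alkene should not react.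

Step 15
Reactants: 19 C10 methyl ketone (C1 OPMB)
Product: 20 C1 primary alcohol
Conditions: DDQ, CH2Cl2/pH 7 buffer (10:1), 0 °C
Reagents that add atoms: none
Why: Oxidative cleavage of the electron-rich 4-methoxybenzyl ether by DDQ, buffered so that the three silyl ethers survive.

Step 16
Reactants: 20 C1 primary alcohol
Product: 22 C1 diphenylsulfonium triflate of the seco keto lactone, via primary triflate 21 (not isolated)
Conditions: Tf2O, 2,6-di-tert-butylpyridine, CH2Cl2, −78 °C; then Ph2S (10 equiv), −78 °C → rt
Reagents that add atoms: trifluoromethanesulfonic anhydride, O=S(=O)(OS(=O)(=O)C(F)(F)F)C(F)(F)F; diphenyl sulfide, c1ccc(cc1)Sc1ccccc1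
Why: Triflation of the only free hydroxyl followed by SN2 S-alkylation of diphenyl sulfide (a known route to alkyldiphenylsulfonium triflates); the non-nucleophilic base, the low temperature and the large excess of sulfide are chosen to outrun attack of the bulky C15 silyl ether oxygen on the triflate.

Step 17
Reactants: 22 C1 diphenylsulfonium triflate of the seco keto lactone
Product: 25 epoxy macrolactone (ten-membered carbocycle; (1R,10R)-1,10-oxirane; saturated C11; C3 OTBS; C15 OTBDPS; C8 OTES), via sulfonium ylide 23 (not isolated), via betaine 24 (not isolated)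
Conditions: LiN(SiMe3)2 (1.05 equiv, syringe pump), THF (0.001 M), −78 → −20 °C
Reagents that add atoms: none
Why: Proposed new method: LiN(SiMe3)2 removes a C1 proton of the diphenylsulfonium salt (the only protons alpha to sulfur, several pKa units more acidic than the ketone or lactone alpha-protons), the unstabilised ylide 23 adds to the C10 methyl ketone to give betaine 24, and the alkoxide displaces Ph2S to form the oxirane; the closest known reaction type is the Corey–Chaykovsky epoxidation of ketones with diphenylsulfonium alkylides and its intramolecular use in epoxide annulations that close five- to seven-membered rings, here extended to a ten-membered ring. The carbocycle closes by 10-exo-trig attack of C1 on the C10 carbonyl and the oxirane by 3-exo-tet displacement at C1 with inversion. C10 is set by the carbonyl face that is attacked and C1 by the orientation of the ylide carbon in the same C–C bond-forming event; both are under substrate control, the seco-chain being folded by the Z-C4=C5 alkene and the trans-fused lactone so that the C1–C2 and C9–C10 bonds lie anti across the forming bond with the C14 methyl turned away from H7 and the C8 silyl ether outside the ring, an arrangement that mirrors the E-1(10) geometry of heliangolides and should lead to the 1R,10R trans-oxirane. The step needs chemoselective ylide formation (secured by the acidity gap and the mild amide base), attack on the ketone and not on the lactone carbonyl (the ketone is more electrophilic and the lactone would require an eight-membered ring), cyclisation over oligomerisation (high dilution and slow addition of base at −78 °C) and trans/facial selectivity (the conformational bias just described). The saturated C11 position and the absence of the angelate remove the Michael acceptors that an ylide would cyclopropanate.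

Step 18
Reactants: 25 epoxy macrolactone
Product: 28 α-methylene epoxy macrolactone (C11=C13), via Mannich base 26 (not isolated), via trimethylammonium iodide 27 (not isolated)
Conditions: LiN(i-Pr)2 (LDA), THF, −78 °C; CH2=NMe2 iodide (Eschenmoser's salt), −78 °C → rt; then MeI, THF, rt; then aq NaHCO3, rt
Reagents that add atoms: Eschenmoser's salt, C=[N+](C)C.[I-]
Why: Mannich reaction of the lithium lactone enolate with Eschenmoser's salt followed by N-methylation and base-induced β-elimination of trimethylamine is the standard α-methylenation of γ-butyrolactones; the transient C11 centre is destroyed in the elimination.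

Step 19
Reactants: 28 α-methylene epoxy macrolactone
Product: 29 C8 alcohol (C3 OTBS and C15 OTBDPS retained)
Conditions: HF·pyridine, pyridine, THF, 0 °C
Reagents that add atoms: none
Why: Acid/fluoride lability decreases in the order TES > TBS > TBDPS, so buffered HF·pyridine at 0 °C should free only the C8 hydroxyl and leave the oxirane closed.

Step 20
Reactants: 29 C8 alcohol; 30 angelic acid ((Z)-2-methylbut-2-enoic acid)
Product: 31 C8 angelate (C3 OTBS; C15 OTBDPS)
Conditions: 30, 2,4,6-trichlorobenzoyl chloride, Et3N, toluene, rt; then 29, toluene, 80 °C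
Reagents that add atoms: none
Why: Yamaguchi-type esterification through the mixed anhydride without a nucleophilic acyl-transfer catalyst acylates the single free (C8) hydroxyl and should keep the Z geometry of the angelate.

Step 21
Reactants: 31 C8 angelate
Product: 32 target, (1R,3S,4Z,6R,7R,8R,10R)-8-angeloyloxy-1,10-epoxy-3,15-dihydroxygermacra-4,11(13)-dien-12,6-olide
Conditions: Bu4NF, AcOH (1:1), THF, 0 °C → rt
Reagents that add atoms: none
Why: Fluoride-mediated cleavage of both silyl ethers, buffered with acetic acid so that the oxirane, the α-methylene lactone and the angelate are not attacked by alkoxide or fluoride.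

## Compound list

1 | but-2-yne-1,4-diol | OCC#CCO | starting material
2 | 4-(tert-butyldiphenylsilyloxy)but-2-yn-1-ol | OCC#CCO[Si](c1ccccc1)(c1ccccc1)C(C)(C)C | intermediate
3 | (Z)-4-(tert-butyldiphenylsilyloxy)-3-iodobut-2-en-1-ol | OC/C=C(\I)CO[Si](c1ccccc1)(c1ccccc1)C(C)(C)C | intermediate
4 | (Z)-4-(tert-butyldiphenylsilyloxy)-3-iodobut-2-enal | O=C/C=C(\I)CO[Si](c1ccccc1)(c1ccccc1)C(C)(C)C | intermediate
5 | (S)-4-benzyl-1,3-oxazolidin-2-one | O=C1OC[C@H](Cc2ccccc2)N1 | starting material
6 | methyl 4-chloro-4-oxobutanoate | COC(=O)CCC(Cl)=O | starting material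
7 | methyl 4-[(S)-4-benzyl-2-oxo-1,3-oxazolidin-3-yl]-4-oxobutanoate | COC(=O)CCC(=O)N1[C@@H](Cc2ccccc2)COC1=O | intermediate
8 | syn-aldol adduct (open-chain methyl ester, C6 hydroxyl, C7 acyl oxazolidinone) | CC(C)(C)[Si](c1ccccc1)(c1ccccc1)OC/C(I)=C/[C@@H](O)[C@H](CC(=O)OC)C(=O)N1[C@@H](Cc2ccccc2)COC1=O | intermediate (not isolated)
9 | lactone imide (trans-γ-butyrolactone, C6 Z-iodoalkenyl, C7 acyl oxazolidinone) | CC(C)(C)[Si](c1ccccc1)(c1ccccc1)OC/C(I)=C/[C@H]1OC(=O)C[C@@H]1C(=O)N1[C@@H](Cc2ccccc2)COC1=O | intermediate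
10 | lactone aldehyde (C8 formyl on C7) | CC(C)(C)[Si](c1ccccc1)(c1ccccc1)OC/C(I)=C/[C@H]1OC(=O)C[C@@H]1C=O | intermediate
11 | homoallylic alcohol (C8 hydroxyl, target configuration) | CC(C)(C)[Si](c1ccccc1)(c1ccccc1)OC/C(I)=C/[C@H]1OC(=O)C[C@@H]1[C@H](O)CC=C | intermediate
12 | C8 triethylsilyl ether of 11 | CC(C)(C)[Si](c1ccccc1)(c1ccccc1)OC/C(I)=C/[C@H]1OC(=O)C[C@@H]1[C@H](O[Si](CC)(CC)CC)CC=C | intermediate
13 | 3-(4-methoxybenzyloxy)propan-1-ol | COc1ccc(cc1)COCCCO | starting material
14 | 3-(4-methoxybenzyloxy)propanal | COc1ccc(cc1)COCCC=O | intermediate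
15 | C3 allylic alcohol, both C3 epimers | COc1ccc(cc1)COCCC(O)/C(CO[Si](c1ccccc1)(c1ccccc1)C(C)(C)C)=C\[C@H]1OC(=O)C[C@@H]1[C@H](O[Si](CC)(CC)CC)CC=C | intermediate
16 | C3 enone | COc1ccc(cc1)COCCC(=O)/C(CO[Si](c1ccccc1)(c1ccccc1)C(C)(C)C)=C\[C@H]1OC(=O)C[C@@H]1[C@H](O[Si](CC)(CC)CC)CC=C | intermediate
17 | (3S)-allylic alcohol | COc1ccc(cc1)COCC[C@H](O)/C(CO[Si](c1ccccc1)(c1ccccc1)C(C)(C)C)=C\[C@H]1OC(=O)C[C@@H]1[C@H](O[Si](CC)(CC)CC)CC=C | intermediate
18 | C3 tert-butyldimethylsilyl ether of 17 | COc1ccc(cc1)COCC[C@H](O[Si](C)(C)C(C)(C)C)/C(CO[Si](c1ccccc1)(c1ccccc1)C(C)(C)C)=C\[C@H]1OC(=O)C[C@@H]1[C@H](O[Si](CC)(CC)CC)CC=C | intermediate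
19 | C10 methyl ketone | COc1ccc(cc1)COCC[C@H](O[Si](C)(C)C(C)(C)C)/C(CO[Si](c1ccccc1)(c1ccccc1)C(C)(C)C)=C\[C@H]1OC(=O)C[C@@H]1[C@H](O[Si](CC)(CC)CC)CC(C)=O | intermediate
20 | C1 primary alcohol | OCC[C@H](O[Si](C)(C)C(C)(C)C)/C(CO[Si](c1ccccc1)(c1ccccc1)C(C)(C)C)=C\[C@H]1OC(=O)C[C@@H]1[C@H](O[Si](CC)(CC)CC)CC(C)=O | intermediate
21 | C1 primary triflate | FC(F)(F)S(=O)(=O)OCC[C@H](O[Si](C)(C)C(C)(C)C)/C(CO[Si](c1ccccc1)(c1ccccc1)C(C)(C)C)=C\[C@H]1OC(=O)C[C@@H]1[C@H](O[Si](CC)(CC)CC)CC(C)=O | intermediate (not isolated)
22 | C1 diphenylsulfonium triflate of the seco keto lactone | [O-]S(=O)(=O)C(F)(F)F.c1ccc(cc1)[S+](c1ccccc1)CC[C@H](O[Si](C)(C)C(C)(C)C)/C(CO[Si](c1ccccc1)(c1ccccc1)C(C)(C)C)=C\[C@H]1OC(=O)C[C@@H]1[C@H](O[Si](CC)(CC)CC)CC(C)=O | intermediate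
23 | C1 diphenylsulfonium ylide | c1ccc(cc1)[S+](c1ccccc1)[CH-]C[C@H](O[Si](C)(C)C(C)(C)C)/C(CO[Si](c1ccccc1)(c1ccccc1)C(C)(C)C)=C\[C@H]1OC(=O)C[C@@H]1[C@H](O[Si](CC)(CC)CC)CC(C)=O | intermediate (not isolated)
24 | macrocyclic betaine (C1 sulfonium, C10 alkoxide) | C1C(=O)O[C@@H]2/C=C(/CO[Si](c3ccccc3)(c3ccccc3)C(C)(C)C)[C@@H](O[Si](C)(C)C(C)(C)C)C[C@H]([S+](c3ccccc3)c3ccccc3)[C@@]([O-])(C)C[C@@H](O[Si](CC)(CC)CC)[C@@H]12 | intermediate (not isolated)
25 | epoxy macrolactone (saturated C11) | C1C(=O)O[C@@H]2/C=C(/CO[Si](c3ccccc3)(c3ccccc3)C(C)(C)C)[C@@H](O[Si](C)(C)C(C)(C)C)C[C@H]3O[C@]3(C)C[C@@H](O[Si](CC)(CC)CC)[C@@H]12 | intermediate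
26 | C11 dimethylaminomethyl lactone (Mannich base, C11 configuration not defined) | CN(C)CC1C(=O)O[C@@H]2/C=C(/CO[Si](c3ccccc3)(c3ccccc3)C(C)(C)C)[C@@H](O[Si](C)(C)C(C)(C)C)C[C@H]3O[C@]3(C)C[C@@H](O[Si](CC)(CC)CC)[C@@H]12 | intermediate (not isolated)
27 | C11 trimethylammoniomethyl lactone iodide | [I-].C[N+](C)(C)CC1C(=O)O[C@@H]2/C=C(/CO[Si](c3ccccc3)(c3ccccc3)C(C)(C)C)[C@@H](O[Si](C)(C)C(C)(C)C)C[C@H]3O[C@]3(C)C[C@@H](O[Si](CC)(CC)CC)[C@@H]12 | intermediate (not isolated)
28 | α-methylene epoxy macrolactone | C=C1C(=O)O[C@@H]2/C=C(/CO[Si](c3ccccc3)(c3ccccc3)C(C)(C)C)[C@@H](O[Si](C)(C)C(C)(C)C)C[C@H]3O[C@]3(C)C[C@@H](O[Si](CC)(CC)CC)[C@@H]12 | intermediate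
29 | C8 alcohol | C=C1C(=O)O[C@@H]2/C=C(/CO[Si](c3ccccc3)(c3ccccc3)C(C)(C)C)[C@@H](O[Si](C)(C)C(C)(C)C)C[C@H]3O[C@]3(C)C[C@@H](O)[C@@H]12 | intermediate
30 | angelic acid | C/C=C(/C)C(=O)O | starting material
31 | C8 angelate, C3 OTBS, C15 OTBDPS | C=C1C(=O)O[C@@H]2/C=C(/CO[Si](c3ccccc3)(c3ccccc3)C(C)(C)C)[C@@H](O[Si](C)(C)C(C)(C)C)C[C@H]3O[C@]3(C)C[C@@H](OC(=O)/C(C)=C\C)[C@@H]12 | intermediate
32 | target heliangolide | C=C1C(=O)O[C@@H]2/C=C(/CO)[C@@H](O)C[C@H]3O[C@]3(C)C[C@@H](OC(=O)/C(C)=C\C)[C@@H]12 | target

## Step count and risks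

Total step count: 21. Longest linear sequence: 19 steps (steps 1–3, 5–8, 10–21).

Steps most likely to fail:

1. Step 17 (Proposed new method). The unstabilised ylide may decompose or oligomerise faster than the ten-membered ring closes, or the addition may show poor trans/facial selectivity. The fallback uses known chemistry, sets out from compound 20 and comes back at compound 25. Dess–Martin oxidation of 20 should give keto aldehyde F1. SmI2-mediated intramolecular pinacol coupling at high dilution (THF, −78 °C → rt), through a chelated ketyl–carbonyl coupling, should give the (1S,10R)-diol F2. Selective mesylation of the secondary C1 hydroxyl (MsCl, Et3N, CH2Cl2, −20 °C) gives C1 mesylate F3. DBU then lets the tertiary C10 alkoxide displace the mesylate with inversion at C1, closing the oxirane to 25.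

2. Step 16. A silyl ether oxygen (mainly C15–O, through a six-membered ring) may attack the primary triflate, or elimination may occur, before the weakly nucleophilic diphenyl sulfide reacts. The fallback sets out from compound 20 and comes back at compound 22. Thioetherification of 20 with PhSSPh and Bu3P should give phenyl sulfide F4. S-phenylation of F4 with diphenyliodonium triflate and catalytic Cu(OAc)2 (1,2-dichloroethane, 80 °C) should give the diphenylsulfonium triflate 22 without an alkyl triflate ever being formed.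

3. Step 7. Facial selectivity may be poor because the reagent must override the Felkin preference of the α-branched aldehyde, and the free C8 hydroxyl may translactonise during work-up. The fallback sets out from compound 10 and comes back at compound 11. Uncatalysed allylation of 10 with allylboronic acid pinacol ester (CH2Cl2, rt) gives C8-epimeric alcohol mixture F5. Dess–Martin oxidation gives allyl ketone F6. Reduction with (S)-2-methyl-CBS-oxazaborolidine and catecholborane, in which reagent control and Felkin hydride delivery reinforce each other, should give 11.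

## Further compounds

F1 | step 17 | keto aldehyde (C1 aldehyde, C10 methyl ketone) | O=CC[C@H](O[Si](C)(C)C(C)(C)C)/C(CO[Si](c1ccccc1)(c1ccccc1)C(C)(C)C)=C\[C@H]1OC(=O)C[C@@H]1[C@H](O[Si](CC)(CC)CC)CC(C)=O
F2 | step 17 | (1S,10R)-1,10-diol macrolactone | C1C(=O)O[C@@H]2/C=C(/CO[Si](c3ccccc3)(c3ccccc3)C(C)(C)C)[C@@H](O[Si](C)(C)C(C)(C)C)C[C@H](O)[C@@](O)(C)C[C@@H](O[Si](CC)(CC)CC)[C@@H]12
F3 | step 17 | C1 mesylate of diol F2 | C1C(=O)O[C@@H]2/C=C(/CO[Si](c3ccccc3)(c3ccccc3)C(C)(C)C)[C@@H](O[Si](C)(C)C(C)(C)C)C[C@H](OS(C)(=O)=O)[C@@](O)(C)C[C@@H](O[Si](CC)(CC)CC)[C@@H]12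
F4 | step 16 | C1 phenyl sulfide | c1ccc(cc1)SCC[C@H](O[Si](C)(C)C(C)(C)C)/C(CO[Si](c1ccccc1)(c1ccccc1)C(C)(C)C)=C\[C@H]1OC(=O)C[C@@H]1[C@H](O[Si](CC)(CC)CC)CC(C)=O
F5 | step 7 | C8-epimeric homoallylic alcohol mixture | CC(C)(C)[Si](c1ccccc1)(c1ccccc1)OC/C(I)=C/[C@H]1OC(=O)C[C@@H]1C(O)CC=C
F6 | step 7 | C8 allyl ketone | CC(C)(C)[Si](c1ccccc1)(c1ccccc1)OC/C(I)=C/[C@H]1OC(=O)C[C@@H]1C(=O)CC=C
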